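**Strategy.** The C8 spiro-epoxide (C8, C17, O) is treated as a masked exocyclic methylene lying γ to the C6 oxygen, so ring B (C5–C10) is closed last, between C7 and C8. A gold(I)-catalysed Conia-ene-type 6-exo-dig cyclisation adds the CH2 terminus (C7) of a C6 silyl enol ether to the internal carbon (C8) of an ethynyl group on C9 and gives, in one operation, the trans-fused 6-keto-8(17)-methylene decalin. The precursor is the ring-A 19,20-lactone (C4, C5, C10 set) carrying a 1-silyloxyvinyl group on C5 and, on C10, the preformed C9 spiro-ether (9,13-epoxy-15,16-olide) with the ethynyl group. C8 is then set by epoxidation directed by the 6β-hydroxyl.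

Key step: step 12

Remarks on the chemistry:
- Locants C1–C20 in names are the labdane locants of the target; α is the face of H-5, β the face of C-20.
- Compounds 3–5 are racemic and are drawn as the enantiomer carried on after the resolution in step 4.
- 3-(Furan-3-yl)propanoic acid is assumed to be a purchasable building block.

Step 1
Reactants: 1 citraconic anhydride; 2 methyl (2E)-penta-2,4-dienoate
Product: 3 racemic endo Diels–Alder anhydride
Conditions: neat (1 in excess), hydroquinone (cat.), 130 °C, sealed tube; crystallisation
Reagents that add atoms: none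
Why: Thermal Diels–Alder reaction: the cyclic dienophile fixes the cis relation of the C19 and C6 carbonyl carbons and creates the C4 quaternary centre, and the methyl-bearing carbon should bond to the unsubstituted diene terminus so that the ester sits on C10 next to C5 (the C10 configuration is reset in step 6).

Step 2
Reactants: 3 racemic endo Diels–Alder anhydride
Product: 4 racemic saturated anhydride
Conditions: H2 (1 atm), Pd/C, EtOAc, rt
Reagents that add atoms: none
Why: Heterogeneous hydrogenation of the isolated cis-disubstituted ring alkene, which should leave anhydride and ester untouched and creates no stereocentre.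

Step 3
Reactants: 4 racemic saturated anhydride
Product: 5 racemic keto acid
Conditions: Me2Zn, Ni(cod)2 (cat.), 2,2'-bipyridine, 4-fluorostyrene, THF, 0 °C to rt; 1 M HCl
Reagents that add atoms: dimethylzinc, C[Zn]C
Why: Nickel-catalysed alkylative ring opening of a cyclic anhydride with a diorganozinc (acyl C–O oxidative addition, transmetalation, reductive elimination) should occur at the less hindered C6 carbonyl next to C5–H, not at the neopentyl C19 carbonyl, and stop at the methyl ketone.

Step 4
Reactants: 5 racemic keto acid; 6 enantiopure 1-phenylethylamine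
Product: 7 1-phenylethylammonium salt of the (1S,2R,3R)-keto acid
Conditions: 6 (0.55 equiv), EtOAc/EtOH, fractional crystallisation to constant rotation
Reagents that add atoms: none
Why: Classical resolution through diastereomeric ammonium carboxylates; the salt carrying the (1S,2R,3R)-acid is taken on (the amine is used as the enantiomer that makes this salt the less soluble one), with the configuration to be secured by X-ray analysis.

Step 5
Reactants: 7 1-phenylethylammonium salt of the (1S,2R,3R)-keto acid
Product: 8 silyl ester silyl enol ether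
Conditions: cold 1 M HCl/EtOAc (free acid); then i-Pr3SiOTf (2.4 equiv), Et3N, CH2Cl2, −20 to 0 °C
Reagents that add atoms: triisopropylsilyl trifluoromethanesulfonate, CC(C)[Si](C(C)C)(C(C)C)OS(=O)(=O)C(F)(F)F
Why: Soft enolisation and O-silylation: the acid becomes the silyl ester and the methyl ketone should give the terminal enol ether, because a C5=C6 double bond would suffer severe allylic strain against the C4 and C10 substituents; this masks the ketone and its acidic hydrogens for steps 6–8.

Step 6
Reactants: 8 silyl ester silyl enol ether; 9 3-(furan-3-yl)propanoic acid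
Product: 11 C10-acylated β-keto ester, via acyl imidazolide 10 (not isolated)
Conditions: 8, LDA (2.1 equiv), THF, −78 °C; then 10 (from 9 and carbonyldiimidazole, THF, rt), −78 to −40 °C; NH4Cl
Reagents that add atoms: none
Why: C-acylation of a lithium ester enolate (crossed Claisen-type condensation) creates the C10 quaternary centre; the acyl group should enter anti to the adjacent C5 silyloxyvinyl group, placing C9 trans to C6 and leaving the ester carbon C20 cis to C6 and C19.

Step 7
Reactants: 11 C10-acylated β-keto ester
Product: 12 (9R)-propargylic alcohol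
Conditions: HC≡CMgBr, anhydrous CeCl3, THF, −78 °C; AcOH quench at −78 °C
Reagents that add atoms: ethynylmagnesium bromide, C#C[Mg]Br
Why: Chelation-controlled 1,2-addition of an alkynyl cerium reagent to an α,α-disubstituted β-keto ester: with ketone and ester carbonyls held syn by the metal, the acetylide should attack the face flanked by the C1 methylene and not by the substituted C5, which gives the C9 configuration needed for a 9α-oxygen; the non-basic reagent and cold quench limit enolisation and retro-aldol cleavage.

Step 8
Reactants: 12 (9R)-propargylic alcohol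
Product: 14 furan keto lactone, via C20 carbinol 13 (not isolated)
Conditions: LiBH4, MeOH (1 equiv), THF, 0 °C to rt; then 1 M HCl/THF, rt
Reagents that add atoms: none
Why: Hydroxyl-assisted borohydride reduction of the β-hydroxy ester (the hindered silyl ester should not be reduced) gives the C20 carbinol, and acid then removes both silyl groups, frees the methyl ketone and lactonises the 1,3-diaxial C20–OH/C19–CO2H pair to the bridged δ-lactone; the tertiary C9–OH cannot reach C19.

Step 9
Reactants: 14 furan keto lactone
Product: 16 butenolide alcohol, via hydroxybutenolide 15 (not isolated)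
Conditions: O2, hν, tetraphenylporphyrin (cat.), i-Pr2NEt, CH2Cl2, −78 °C; then MeOH, NaBH4, −40 °C; 1 M HCl to pH 3
Reagents that add atoms: oxygen, O=O
Why: [4+2] photooxygenation of the 3-alkylfuran and base-induced (Kornblum–DeLaMare-type) opening of the endoperoxide at the less hindered position gives the 4-alkyl-5-hydroxybutenolide, whose masked aldehyde should be reduced much faster than the very hindered C6 methyl ketone and relactonise on acidification to the 4-substituted butenolide.

Step 10
Reactants: 16 butenolide alcohol
Product: 17 spiro lactone methyl ketone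
Conditions: DBU (0.5 equiv), CH2Cl2, rt
Reagents that add atoms: none
Why: Intramolecular oxa-Michael addition (5-exo-trig) of the tertiary C9 hydroxyl to the butenolide β-carbon C13 forms the spiro tetrahydrofuran; the addition is reversible under base, so the required 13R epimer (C14 syn to C10) is separated and the 13S epimer re-equilibrated.

Step 11
Reactants: 17 spiro lactone methyl ketone
Product: 18 TBS enol ether
Conditions: t-BuMe2SiOTf, Et3N, CH2Cl2, −78 to 0 °C
Reagents that add atoms: tert-butyldimethylsilyl trifluoromethanesulfonate, CC(C)(C)[Si](C)(C)OS(=O)(=O)C(F)(F)F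
Why: Soft enolisation of the methyl ketone gives only the terminal silyl enol ether, since C5 lies between two quaternary carbons; lactones and alkyne should be untouched.

Step 12
Reactants: 18 TBS enol ether
Product: 19 6-keto-8(17)-ene tricycle
Conditions: [JohnPhosAu(NCMe)]SbF6 (5 mol %), CH2Cl2/MeOH (10:1), rt
Reagents that add atoms: none
Why: The cationic gold(I) complex π-activates the terminal alkyne, the silyl enol ether attacks anti through its CH2 carbon (C7) at the internal alkyne carbon (C8), methanol removes the silyl group from the silyloxocarbenium ion and protodeauration of the vinylgold species releases the exocyclic methylene and the catalyst. The closest known reaction type is the gold(I)-catalysed Conia-ene-type carbocyclisation of silyl enol ethers onto terminal alkynes. Ring B closes in the 6-exo-dig mode (C7, C6, C5, C10, C9, C8 in the ring, C17 outside). No new stereocentre is formed: the trans ring fusion is fixed by the trans-diequatorial C5 and C10 substituents, and C8 stays sp2 so that its configuration is set in step 14. The step needs 6-exo over 7-endo closure and reaction through C7 only; Markovnikov activation of the terminal alkyne directs attack to C8, and the enol ether has no other nucleophilic terminus because C5 is blocked by two quaternary neighbours. Alkyne hydration and simple protodesilylation are the competing paths and are limited by using only a small amount of methanol.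

Step 13
Reactants: 19 6-keto-8(17)-ene tricycle
Product: 20 6β-alcohol
Conditions: NaBH4, MeOH/CH2Cl2, −40 °C; cold dilute HCl
Reagents that add atoms: none
Why: Hydride reduction of the cyclohexanone: the β face of C6 is screened by the axial C20 methylene and the C19 carbonyl, so hydride should add from the α face to give the axial 6β-alcohol (6R); low temperature keeps both lactones intact and avoids conjugation of the β,γ double bond.

Step 14
Reactants: 20 6β-alcohol
Product: 21 8β,17-epoxy alcohol
Conditions: VO(acac)2 (10 mol %), t-BuOOH, CH2Cl2, 0 °C to rt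
Reagents that add atoms: tert-butyl hydroperoxide, CC(C)(C)OO
Why: Vanadium-catalysed hydroxyl-directed epoxidation of a homoallylic alcohol: the axial 6β-OH should deliver oxygen to the β face of the C8=C17 double bond (1,3-diaxial relationship), giving the 8R epoxide with oxygen axial and the methylene equatorial.

Step 15
Reactants: 21 8β,17-epoxy alcohol
Product: 22 6β-acetate
Conditions: Ac2O, DMAP (cat.), pyridine, 0 °C to rt
Reagents that add atoms: acetic anhydride, CC(=O)OC(C)=O
Why: DMAP-catalysed acylation of the hindered axial alcohol with retention at C6, run without strong base to avoid translactonisation of the 6β-oxygen onto C19.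

Step 16
Reactants: 22 6β-acetate
Product: 23 15-lactol
Conditions: disiamylborane, THF, 0 °C to rt; aqueous NaHCO3 (non-oxidative work-up)
Reagents that add atoms: none
Why: Chemoselective partial reduction of the γ-lactone to the lactol with a hindered dialkylborane, a reagent that should leave the acetate, the α-quaternary δ-lactone and the epoxide untouched.

Step 17
Reactants: 23 15-lactol
Product: 25 target triepoxylabdenolide, via lactol mesylate 24 (not isolated)
Conditions: MsCl, Et3N (excess), CH2Cl2, −40 °C to rt; basic work-up, Et3N-deactivated silica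
Reagents that add atoms: none
Why: Sulfonylation of the lactol and base-induced elimination (glycal-type enol ether formation) can only give the C14=C15 double bond because C13 is quaternary; acetate, epoxide and lactone should survive the basic, non-aqueous conditions.

**Compound list**

1 | citraconic anhydride (3-methylfuran-2,5-dione) | CC1=CC(=O)OC1=O | starting material
2 | methyl (2E)-penta-2,4-dienoate | COC(=O)/C=C/C=C | starting material
3 | racemic endo Diels–Alder anhydride: methyl 7a-methyl-1,3-dioxo-1,3,3a,4,7,7a-hexahydro-2-benzofuran-4-carboxylate, ester (on C10) cis to the anhydride carbons C6/C19, 4-Me and H-5 on the other face | COC(=O)[C@@H]1C=CC[C@]2(C)C(=O)OC(=O)[C@H]12 | intermediate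
4 | racemic saturated anhydride: methyl 7a-methyl-1,3-dioxooctahydro-2-benzofuran-4-carboxylate, relative configuration as in 3 | COC(=O)[C@@H]1CCC[C@]2(C)C(=O)OC(=O)[C@H]12 | intermediate
5 | racemic keto acid: (1S*,2R*,3R*)-2-acetyl-3-(methoxycarbonyl)-1-methylcyclohexane-1-carboxylic acid (ring C1/C2/C3 = C4/C5/C10 of the target) | COC(=O)[C@@H]1CCC[C@](C)(C(O)=O)[C@@H]1C(C)=O | intermediate
6 | 1-phenylethylamine (enantiopure; its stereocentre is left unspecified in the SMILES of 6 and 7) | CC(N)c1ccccc1 | starting material
7 | 1-phenylethylammonium (1S,2R,3R)-2-acetyl-3-(methoxycarbonyl)-1-methylcyclohexane-1-carboxylate | COC(=O)[C@@H]1CCC[C@](C)(C([O-])=O)[C@@H]1C(C)=O.CC([NH3+])c1ccccc1 | intermediate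
8 | silyl ester silyl enol ether: 4β-CO2Si(i-Pr)3, 4α-Me, 5β-[1-(triisopropylsilyloxy)ethenyl] (5α-H), 10β-CO2Me (10α-H) cyclohexane | COC(=O)[C@@H]1CCC[C@](C)(C(=O)O[Si](C(C)C)(C(C)C)C(C)C)[C@@H]1C(=C)O[Si](C(C)C)(C(C)C)C(C)C | intermediate
9 | 3-(furan-3-yl)propanoic acid | OC(=O)CCc1ccoc1 | starting material
10 | acyl imidazolide: 3-(furan-3-yl)-1-(1H-imidazol-1-yl)propan-1-one | O=C(CCc1ccoc1)n1ccnc1 | intermediate
11 | C10-acylated β-keto ester: as 8 but C10 quaternary with 10β-CO2Me and 10α-[3-(furan-3-yl)propanoyl] (C9 ketone) | O=C(CCc1ccoc1)[C@@]2(C(=O)OC)CCC[C@](C)(C(=O)O[Si](C(C)C)(C(C)C)C(C)C)[C@@H]2C(=C)O[Si](C(C)C)(C(C)C)C(C)C | intermediate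
12 | (9R)-propargylic alcohol: as 11 but C9 carries OH, ethynyl (C8≡C17) and the 2-(furan-3-yl)ethyl chain | C#C[C@](O)(CCc1ccoc1)[C@@]2(C(=O)OC)CCC[C@](C)(C(=O)O[Si](C(C)C)(C(C)C)C(C)C)[C@@H]2C(=C)O[Si](C(C)C)(C(C)C)C(C)C | intermediate
13 | C20 carbinol: as 12 but 10β-CH2OH in place of 10β-CO2Me | C#C[C@](O)(CCc1ccoc1)[C@@]2(CO)CCC[C@](C)(C(=O)O[Si](C(C)C)(C(C)C)C(C)C)[C@@H]2C(=C)O[Si](C(C)C)(C(C)C)C(C)C | intermediate
14 | furan keto lactone: ring-A 19,20-olide (3-oxabicyclo[3.3.1]nonan-2-one), 4α-Me, 5β-acetyl, C10 bearing (9R)-C(OH)(C≡CH)CH2CH2(furan-3-yl) | C#C[C@](O)(CCc1ccoc1)[C@]23CCC[C@](C)(C(=O)OC2)[C@@H]3C(C)=O | intermediate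
15 | hydroxybutenolide: as 14 with the furan replaced by 5-hydroxy-2-oxo-2,5-dihydrofuran-4-yl (C16 epimers) | C#C[C@](O)(CCC1=CC(=O)OC1O)[C@]23CCC[C@](C)(C(=O)OC2)[C@@H]3C(C)=O | intermediate
16 | butenolide alcohol: as 14 with the furan replaced by 5-oxo-2,5-dihydrofuran-3-yl (13-en-15,16-olide), 9-OH free | C#C[C@](O)(CCC1=CC(=O)OC1)[C@]23CCC[C@](C)(C(=O)OC2)[C@@H]3C(C)=O | intermediate
17 | spiro lactone methyl ketone: (9R,13R)-9,13-epoxy-15,16-olide spiro unit on C10 with 9-ethynyl, ring-A 19,20-olide, 5β-acetyl | C#C[C@]2(CC[C@]3(CC(=O)OC3)O2)[C@]23CCC[C@](C)(C(=O)OC2)[C@@H]3C(C)=O | intermediate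
18 | TBS enol ether: as 17 with 5β-[1-(tert-butyldimethylsilyloxy)ethenyl] | C#C[C@]2(CC[C@]3(CC(=O)OC3)O2)[C@]23CCC[C@](C)(C(=O)OC2)[C@@H]3C(=C)O[Si](C)(C)C(C)(C)C | intermediate
19 | 6-keto-8(17)-ene tricycle: (13R)-9α,13-epoxy-6-oxolabd-8(17)-ene-15,16:19,20-diolide | O=C1CC(=C)[C@]2(CC[C@]3(CC(=O)OC3)O2)[C@]23CCC[C@](C)(C(=O)OC2)[C@H]13 | intermediate
20 | 6β-alcohol: (6R,13R)-9α,13-epoxy-6β-hydroxylabd-8(17)-ene-15,16:19,20-diolide | O[C@@H]1CC(=C)[C@]2(CC[C@]3(CC(=O)OC3)O2)[C@]23CCC[C@](C)(C(=O)OC2)[C@H]13 | intermediate
21 | 8β,17-epoxy alcohol: (6R,8R,13R)-8β,17:9α,13-diepoxy-6β-hydroxylabdane-15,16:19,20-diolide | O[C@@H]1C[C@@]2(CO2)[C@]2(CC[C@]3(CC(=O)OC3)O2)[C@]23CCC[C@](C)(C(=O)OC2)[C@H]13 | intermediate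
22 | 6β-acetate of 21 | CC(=O)O[C@@H]1C[C@@]2(CO2)[C@]2(CC[C@]3(CC(=O)OC3)O2)[C@]23CCC[C@](C)(C(=O)OC2)[C@H]13 | intermediate
23 | 15-lactol: 6β-acetoxy-8β,17:9α,13:15,16-triepoxy-15-hydroxylabdan-19,20-olide (C15 epimers) | CC(=O)O[C@@H]1C[C@@]2(CO2)[C@]2(CC[C@]3(CC(O)OC3)O2)[C@]23CCC[C@](C)(C(=O)OC2)[C@H]13 | intermediate
24 | lactol mesylate: 15-O-methanesulfonate of 23 | CC(=O)O[C@@H]1C[C@@]2(CO2)[C@]2(CC[C@]3(CC(OS(C)(=O)=O)OC3)O2)[C@]23CCC[C@](C)(C(=O)OC2)[C@H]13 | intermediate
25 | (4S,5R,6R,8R,9S,10S,13R)-6β-acetoxy-8β,17:9α,13:15,16-triepoxylabd-14-en-19,20-olide | CC(=O)O[C@@H]1C[C@@]2(CO2)[C@]2(CC[C@]3(C=COC3)O2)[C@]23CCC[C@](C)(C(=O)OC2)[C@H]13 | target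

**Totals.** Total step count: 17. Longest linear sequence: 17 steps (from 1 and 2).

**Steps most likely to fail**

1. Step 12 (key step). Gold-mediated hydration of the alkyne or protodesilylation of the enol ether may outrun C–C bond formation at C8, which is flanked by the fully substituted C9. Fallback (sets out from 18, returns at 19): iodination of 18 with N-iodosuccinimide (THF, −78 °C) should give the α-iodo ketone F1. Irradiation with catalytic hexabutylditin in benzene should then trigger an iodine-atom-transfer radical cyclisation, in which the α-keto radical at C7 attacks C8 in the 6-exo-dig mode, to give the vinyl iodide F2. Tributyltin hydride/AIBN reduces the C17–I bond to give 19.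

2. Step 7. The acetylide may attack through an open, non-chelated transition state and so add mainly to the other face of the C9 ketone. Fallback (sets out from 8, returns at 14): the enolate of 8 is acylated with the imidazolide of 3-(trimethylsilyl)propiolic acid to give the ynone F3. 2-(Furan-3-yl)ethylcerium dichloride (from 3-(2-iodoethyl)furan, t-BuLi, CeCl3) is then added to the ketone, so that the same facial bias that misdirected the acetylide now gives the required C9 epimer, the silyl alkyne carbinol F4. Reduction and acid treatment as in step 8 give the silyl alkyne keto lactone F5, and K2CO3/MeOH removes the C-silyl group to give 14.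

3. Step 10. The two faces of the butenolide differ little, so facial selectivity at C13 may be poor and recycling inefficient. Fallback (sets out from 14, returns at 17): photooxygenation as in step 9 without the borohydride stage gives the hydroxybutenolide 15, which is isolated and converted with MeOH/PPTS into the methyl acetal F6. DBU then effects the oxa-Michael addition on this closed pseudo-ester to give the spiro methoxy lactone F7 under thermodynamic control; the bulkier acetal-bearing C16 arm should take the side of the slim ethynyl group, trans to C10, which is the required C13 configuration. Mild aqueous acid hydrolyses the acetal to the spiro lactol lactone F8, and sodium borohydride followed by acidification gives 17.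

**Further compounds**

F1 | step 12 | α-iodo ketone: as 17 with 5β-iodoacetyl | C#C[C@]2(CC[C@]3(CC(=O)OC3)O2)[C@]23CCC[C@](C)(C(=O)OC2)[C@@H]3C(=O)CI
F2 | step 12 | vinyl iodide: as 19 with C17 carrying iodine (E/Z mixture) | O=C1CC(=CI)[C@]2(CC[C@]3(CC(=O)OC3)O2)[C@]23CCC[C@](C)(C(=O)OC2)[C@H]13
F3 | step 7 | ynone: as 11 with 10α-[3-(trimethylsilyl)propioloyl] | C[Si](C)(C)C#CC(=O)[C@@]1(C(=O)OC)CCC[C@](C)(C(=O)O[Si](C(C)C)(C(C)C)C(C)C)[C@@H]1C(=C)O[Si](C(C)C)(C(C)C)C(C)C
F4 | step 7 | silyl alkyne carbinol: as 12 with a trimethylsilyl group on C17 | C[Si](C)(C)C#C[C@](O)(CCc1ccoc1)[C@@]2(C(=O)OC)CCC[C@](C)(C(=O)O[Si](C(C)C)(C(C)C)C(C)C)[C@@H]2C(=C)O[Si](C(C)C)(C(C)C)C(C)C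
F5 | step 7 | silyl alkyne keto lactone: as 14 with a trimethylsilyl group on C17 | C[Si](C)(C)C#C[C@](O)(CCc1ccoc1)[C@]23CCC[C@](C)(C(=O)OC2)[C@@H]3C(C)=O
F6 | step 10 | methyl acetal: as 15 with 5-methoxy in place of 5-hydroxy (C16 epimers) | C#C[C@](O)(CCC1=CC(=O)OC1OC)[C@]23CCC[C@](C)(C(=O)OC2)[C@@H]3C(C)=O
F7 | step 10 | spiro methoxy lactone: as 17 with 16-methoxy (C16 epimers) | C#C[C@]2(CC[C@]3(CC(=O)OC3OC)O2)[C@]23CCC[C@](C)(C(=O)OC2)[C@@H]3C(C)=O
F8 | step 10 | spiro lactol lactone: as 17 with 16-hydroxy (C16 epimers) | C#C[C@]2(CC[C@]3(CC(=O)OC3O)O2)[C@]23CCC[C@](C)(C(=O)OC2)[C@@H]3C(C)=O
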